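**Retrosynthetic overview**

1. Ring labels: A (OH, aryloxy, CH2CH2), B (para O/CH2CH2), C (CH2 on C1, aryloxy on C2, OH on C3), D (meta O/CH2CH2). Marchantin C (14) comes from its dimethyl ether 13 by BBr3.
2. Key disconnection: the 18-membered ring of 13 is opened at the C(sp2)–C(sp3) bond between C1 of ring C and the CH2 of the B–C bridge. This gives seco compound 12, with iodine on C1 of ring C and an N-acyloxyphthalimide on the ring B chain; closure is a nickel-electrocatalytic decarboxylative radical coupling.
3. Enabling feature: ring C carries its three substituents on adjacent atoms C1, C2 and C3, so the iodine is bought in place as 2-iodo-6-methoxyphenol. The bridge CH2 that bonds to C1 is the alpha carbon of a 3-(4-oxyphenyl)propanoic acid on ring B, one CO2 away from the radical that is needed.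
4. 12 comes from acid 11, made by Wittig union and diimide reduction of aldehyde 3 (rings A–B, Ullmann ether) and phosphonium salt 7 (rings C–D, Chan–Lam ether).
5. Ring order: all four benzene rings are bought; the macrocycle is the only ring formed, in the last step but one.

Key step: step 8

Remark: the Wittig reaction of step 4 is expected to give both alkene isomers; the mixture is carried on because the double bond is saturated in step 5.

**Route**

Step 1
Reactants: 1 methyl 3-(4-hydroxyphenyl)propanoate; 2 3-bromo-4-methoxybenzaldehyde
Product: 3 methyl 3-[4-(5-formyl-2-methoxyphenoxy)phenyl]propanoate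
Conditions: CuI (10 mol%), N,N-dimethylglycine hydrochloride (30 mol%), Cs2CO3, 1,4-dioxane, 100 °C
Reagents that add atoms: none
Why: Ligand-accelerated Ullmann diaryl ether synthesis, in which the caesium phenoxide of the unhindered phenol 1 displaces bromide from 2 at copper, should join rings A and B, since this coupling is known to tolerate aldehydes and esters.

Step 2
Reactants: 4 2-iodo-6-methoxyphenol; 5 [3-(hydroxymethyl)phenyl]boronic acid
Product: 6 [3-(2-iodo-6-methoxyphenoxy)phenyl]methanol
Conditions: Cu(OAc)2 (50 mol%), pyridine, 4 Å molecular sieves, CH2Cl2, O2 (1 atm), rt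
Reagents that add atoms: none
Why: Chan–Lam oxidative coupling transfers the aryl group from boron to the phenol oxygen at room temperature through a trivalent copper aryl phenoxide, a diaryl ether method that accepts phenols with two ortho substituents (ortho-iodophenols included) and should leave the aryl iodide and the primary alcohol untouched.

Step 3
Reactants: 6 [3-(2-iodo-6-methoxyphenoxy)phenyl]methanol
Product: 7 {[3-(2-iodo-6-methoxyphenoxy)phenyl]methyl}(triphenyl)phosphonium bromide
Conditions: PPh3·HBr, MeCN, reflux
Reagents that add atoms: triphenylphosphine hydrobromide, Br.P(c1ccccc1)(c1ccccc1)c1ccccc1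
Why: The acid salt turns the benzylic alcohol into the benzylic bromide in the flask and triphenylphosphine quaternises it at once (SN2), a standard one-flask preparation of benzylphosphonium salts that should not affect the aryl iodide or the methyl ether.

Step 4
Reactants: 7 {[3-(2-iodo-6-methoxyphenoxy)phenyl]methyl}(triphenyl)phosphonium bromide; 3 methyl 3-[4-(5-formyl-2-methoxyphenoxy)phenyl]propanoate
Product: 9 methyl 3-{4-[5-{2-[3-(2-iodo-6-methoxyphenoxy)phenyl]ethenyl}-2-methoxyphenoxy]phenyl}propanoate (E/Z mixture), via phosphonium ylide 8 (not isolated)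
Conditions: K2CO3, 18-crown-6 (cat.), CH2Cl2, reflux
Reagents that add atoms: none
Why: Wittig olefination of the aromatic aldehyde with the semi-stabilised benzylic ylide, formed under solid–liquid phase-transfer conditions, should give the stilbene as an E/Z mixture, the mild carbonate base sparing the methyl ester and the aryl iodide.

Step 5
Reactants: 9 methyl 3-{4-[5-{2-[3-(2-iodo-6-methoxyphenoxy)phenyl]ethenyl}-2-methoxyphenoxy]phenyl}propanoate (E/Z mixture)
Product: 10 methyl 3-{4-[5-{2-[3-(2-iodo-6-methoxyphenoxy)phenyl]ethyl}-2-methoxyphenoxy]phenyl}propanoate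
Conditions: TsNHNH2 (excess, in portions), NaOAc, THF/H2O, reflux
Reagents that add atoms: none
Why: Diimide reduction, in which diimide made in the flask delivers two hydrogen atoms to the C=C bond through a concerted cyclic transition state, cannot cleave the C–I bond as hydrogenation over palladium would, and both alkene isomers should converge on the bibenzyl.

Step 6
Reactants: 10 methyl 3-{4-[5-{2-[3-(2-iodo-6-methoxyphenoxy)phenyl]ethyl}-2-methoxyphenoxy]phenyl}propanoate
Product: 11 3-{4-[5-{2-[3-(2-iodo-6-methoxyphenoxy)phenyl]ethyl}-2-methoxyphenoxy]phenyl}propanoic acid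
Conditions: LiOH·H2O, THF/MeOH/H2O, rt; then 1 M HCl
Reagents that add atoms: lithium hydroxide, [Li+].[OH-]
Why: Saponification by acyl–oxygen cleavage of the unhindered methyl ester should be clean, as aryl ethers and the aryl iodide are inert to hydroxide at room temperature.

Step 7
Reactants: 11 3-{4-[5-{2-[3-(2-iodo-6-methoxyphenoxy)phenyl]ethyl}-2-methoxyphenoxy]phenyl}propanoic acid
Product: 12 1,3-dioxoisoindolin-2-yl 3-{4-[5-{2-[3-(2-iodo-6-methoxyphenoxy)phenyl]ethyl}-2-methoxyphenoxy]phenyl}propanoate
Conditions: N-hydroxyphthalimide, N,N'-diisopropylcarbodiimide, DMAP (cat.), CH2Cl2, rt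
Reagents that add atoms: N-hydroxyphthalimide, ON1C(=O)c2ccccc2C1=O
Why: Carbodiimide (Steglich-type) esterification of the primary acid with N-hydroxyphthalimide is the standard route to redox-active esters and involves no other functional group of 11.

Step 8
Reactants: 12 1,3-dioxoisoindolin-2-yl 3-{4-[5-{2-[3-(2-iodo-6-methoxyphenoxy)phenyl]ethyl}-2-methoxyphenoxy]phenyl}propanoate
Product: 13 marchantin C dimethyl ether (18-membered macrocycle, both phenols as methyl ethers)
Conditions: NiCl2·6H2O (30 mol%), 2,2'-bipyridine (30 mol%), AgNO3 (0.3 equiv), LiCl, NMP, Mg anode / reticulated vitreous carbon cathode, undivided cell, constant current, slow addition of 12 (final 2 mM), rt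
Reagents that add atoms: none
Why: Proposed new method: cathodically generated zerovalent nickel–bipyridine inserts into the C1–I bond of ring C to give a divalent aryl nickel iodide, while one-electron reduction of the N-acyloxyphthalimide (at the silver-coated cathode or by low-valent nickel) expels phthalimide anion and CO2 and leaves the primary 2-arylethyl radical on the ring B chain; capture of this radical by the aryl nickel centre of the same molecule gives a trivalent aryl(alkyl)nickel species whose reductive elimination forms the C(sp2)–C(sp3) bond. The closest known reaction type is the intermolecular nickel-catalysed electroreductive decarboxylative arylation of redox-active esters with aryl iodides and bromides, which is proposed here for the first time as a macrocyclisation. The ring is closed head to tail: radical capture gives a 19-membered nickelacycle that contracts to the 18-membered ring on reductive elimination, the new bond being the one between C1 of ring C and the bridge CH2. No stereocentre is formed. The step needs ring closure to win over oligomerisation, over reduction of the radical to the ethyl compound and over radical dimerisation: slow addition to about 2 mM suppresses intermolecular capture, the iodide makes oxidative addition faster than ester reduction so that the aryl nickel acceptor is in place before the radical is formed, and the site of coupling is fixed because the chain carries a single aryl halide (at C1 of ring C) and a single ester on the unstrained meta/para-linked perimeter of the natural product.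

Step 9
Reactants: 13 marchantin C dimethyl ether
Product: 14 marchantin C
Conditions: BBr3, CH2Cl2, −78 °C to rt; then H2O
Reagents that add atoms: none
Why: BBr3 ether cleavage proceeds by coordination to the methoxy oxygen and SN2 attack of bromide on the methyl group, so both aryl methyl ethers should be cleaved while the diaryl ether bonds, which offer no sp3 carbon, stay intact.

**Compound list**

1 | methyl 3-(4-hydroxyphenyl)propanoate | COC(=O)CCc1ccc(O)cc1 | starting material
2 | 3-bromo-4-methoxybenzaldehyde | COc1ccc(C=O)cc1Br | starting material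
3 | methyl 3-[4-(5-formyl-2-methoxyphenoxy)phenyl]propanoate | COC(=O)CCc1ccc(Oc2cc(C=O)ccc2OC)cc1 | intermediate
4 | 2-iodo-6-methoxyphenol | COc1cccc(I)c1O | starting material
5 | [3-(hydroxymethyl)phenyl]boronic acid | OCc1cccc(c1)B(O)O | starting material
6 | [3-(2-iodo-6-methoxyphenoxy)phenyl]methanol | COc1cccc(I)c1Oc1cccc(CO)c1 | intermediate
7 | {[3-(2-iodo-6-methoxyphenoxy)phenyl]methyl}(triphenyl)phosphonium bromide | COc1cccc(I)c1Oc1cccc(C[P+](c2ccccc2)(c2ccccc2)c2ccccc2)c1.[Br-] | intermediate
8 | phosphonium ylide of 7 | COc1cccc(I)c1Oc1cccc(C=P(c2ccccc2)(c2ccccc2)c2ccccc2)c1 | intermediate (not isolated)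
9 | methyl 3-{4-[5-{2-[3-(2-iodo-6-methoxyphenoxy)phenyl]ethenyl}-2-methoxyphenoxy]phenyl}propanoate (E/Z mixture) | COC(=O)CCc1ccc(Oc2cc(C=Cc3cccc(Oc4c(I)cccc4OC)c3)ccc2OC)cc1 | intermediate
10 | methyl 3-{4-[5-{2-[3-(2-iodo-6-methoxyphenoxy)phenyl]ethyl}-2-methoxyphenoxy]phenyl}propanoate | COC(=O)CCc1ccc(Oc2cc(CCc3cccc(Oc4c(I)cccc4OC)c3)ccc2OC)cc1 | intermediate
11 | 3-{4-[5-{2-[3-(2-iodo-6-methoxyphenoxy)phenyl]ethyl}-2-methoxyphenoxy]phenyl}propanoic acid | OC(=O)CCc1ccc(Oc2cc(CCc3cccc(Oc4c(I)cccc4OC)c3)ccc2OC)cc1 | intermediate
12 | 1,3-dioxoisoindolin-2-yl 3-{4-[5-{2-[3-(2-iodo-6-methoxyphenoxy)phenyl]ethyl}-2-methoxyphenoxy]phenyl}propanoate | O=C(CCc1ccc(Oc2cc(CCc3cccc(Oc4c(I)cccc4OC)c3)ccc2OC)cc1)ON1C(=O)c2ccccc2C1=O | intermediate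
13 | marchantin C dimethyl ether | COc1ccc2cc1Oc1ccc(cc1)CCc1cccc(OC)c1Oc1cccc(c1)CC2 | intermediate
14 | marchantin C | Oc1ccc2cc1Oc1ccc(cc1)CCc1cccc(O)c1Oc1cccc(c1)CC2 | target

**Step count and risks**

Total step count: 9. Longest linear sequence: 8 steps (steps 2 to 9, from 4 and 5).

Steps most likely to fail:

1. Step 8 (proposed new method). The radical may be formed before, or away from, an aryl nickel centre, so that hydrodecarboxylation to the ethyl compound, radical dimerisation or intermolecular capture (oligomers) outruns ring closure. The fallback uses known chemistry, sets out from acid 11 and returns at 13. Kochi oxidative decarboxylation of 11 (Pb(OAc)4, Cu(OAc)2 cat., pyridine, benzene, 80 °C) should give the styrene 2-(3-{2-[3-(4-ethenylphenoxy)-4-methoxyphenyl]ethyl}phenoxy)-1-iodo-3-methoxybenzene F1. Anti-Markovnikov hydroboration with 9-BBN (THF, rt) gives 9-{2-[4-(5-{2-[3-(2-iodo-6-methoxyphenoxy)phenyl]ethyl}-2-methoxyphenoxy)phenyl]ethyl}-9-borabicyclo[3.3.1]nonane F2, which is not isolated. It is added slowly to PdCl2(dppf), AsPh3 and Cs2CO3 in DMF/THF/H2O at 60 °C; this B-alkyl Suzuki–Miyaura macrocyclisation forms the same C1–CH2 bond and reaches 13.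

2. Step 2. Aryl transfer to the phenol flanked by iodine and methoxy may be slow, so that protodeboronation and oxidative loss of the boronic acid consume the partner first. The fallback sets out from 4 and returns at 6. Commercial methyl 3-iodobenzoate is converted in one flask (mCPBA, TsOH·H2O, MeCN; then 1,3,5-trimethoxybenzene) into [3-(methoxycarbonyl)phenyl](2,4,6-trimethoxyphenyl)iodonium 4-methylbenzenesulfonate F3. Metal-free O-arylation of 4 (t-BuOK, THF, 40 °C; ligand coupling at iodine with transfer of the electron-poorer aryl group, insensitive to ortho substituents on the phenol) should give methyl 3-(2-iodo-6-methoxyphenoxy)benzoate F4. Reduction of F4 with i-Bu2AlH (CH2Cl2, −78 to 0 °C) gives 6.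

3. Step 1. Activation of the electron-rich, ortho-methoxy-substituted aryl bromide at copper may be sluggish, so that hydrolysis of the methyl ester and base-induced degradation of the aldehyde by carbonate at 100 °C compete. The fallback sets out from 1 and returns at 3. Chan–Lam coupling of 1 with commercial (5-formyl-2-methoxyphenyl)boronic acid (Cu(OAc)2, pyridine, 4 Å molecular sieves, CH2Cl2, O2, rt) replaces activation of the bromide by transmetalation from boron at room temperature, uses no carbonate base, and should give 3 directly.

**Further compounds**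

F1 | step 8 | 2-(3-{2-[3-(4-ethenylphenoxy)-4-methoxyphenyl]ethyl}phenoxy)-1-iodo-3-methoxybenzene | C=Cc1ccc(Oc2cc(CCc3cccc(Oc4c(I)cccc4OC)c3)ccc2OC)cc1
F2 | step 8 | 9-{2-[4-(5-{2-[3-(2-iodo-6-methoxyphenoxy)phenyl]ethyl}-2-methoxyphenoxy)phenyl]ethyl}-9-borabicyclo[3.3.1]nonane | COc1cccc(I)c1Oc1cccc(CCc2ccc(OC)c(Oc3ccc(CCB4C5CCCC4CCC5)cc3)c2)c1
F3 | step 2 | [3-(methoxycarbonyl)phenyl](2,4,6-trimethoxyphenyl)iodonium 4-methylbenzenesulfonate | COC(=O)c1cccc(c1)[I+]c1c(OC)cc(OC)cc1OC.Cc1ccc(cc1)S(=O)(=O)[O-]
F4 | step 2 | methyl 3-(2-iodo-6-methoxyphenoxy)benzoate | COC(=O)c1cccc(Oc2c(I)cccc2OC)c1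
F0 | step 1 | none | none
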